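**Strategy.** Everything rests on disconnecting the chain between the unbranched CH2 (third carbon beyond the methyl-bearing stereocentre) and the methyl-bearing sp2 carbon of the (Z)-trisubstituted C(CH3)=CH alkene. The key step exploits this alkene: its geometry is established earlier in a (Z)-vinyl iodide on the bis-furan half and carried over with retention, while the CH2 is unmasked from a terminal vinyl group on the tetronate half by chemoselective hydroboration (a temporary C–B bond). One B-alkyl Suzuki–Miyaura operation thus unites both complete halves, the (S) centre and the (Z)-ylidene lactone ring already in place, leaving only O-demethylation. The precursor is a terminal alkene plus a vinyl iodide.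

Key step: step 11

Remark: compounds 1, 3, 10 and 11 are taken to be commercial; the descriptors read from the structure are (S) at the methyl-bearing carbon and (Z) at both the exocyclic and the chain alkene.

**Step 1**
Reactants: 1 3-methyltetronic acid (4-hydroxy-3-methylfuran-2(5H)-one)
Product: 2 4-methoxy-3-methylfuran-2(5H)-one
Conditions: Me2SO4, K2CO3, acetone, reflux
Reagents that add atoms: dimethyl sulfate, COS(=O)(=O)OC
Why: O-methylation of the vinylogous carboxylic acid with a hard alkylating agent (Williamson-type alkylation at the enolate oxygen) should give the methyl tetronate, masking the acidic hydroxyl for the base-mediated steps that follow.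

**Step 2**
Reactants: 3 (R)-4-benzyl-3-propionyloxazolidin-2-one
Product: 4 (R)-4-benzyl-3-[(S)-2-methylpent-4-enoyl]oxazolidin-2-one
Conditions: NaHMDS, THF, −78 °C; allyl iodide, −78 to −40 °C
Reagents that add atoms: allyl iodide, C=CCI
Why: Evans asymmetric alkylation, in which the chelated (Z)-sodium enolate is allylated on the face opposite the benzyl group of the (R)-auxiliary, should set the (S) methyl-bearing stereocentre.

**Step 3**
Reactants: 4 (R)-4-benzyl-3-[(S)-2-methylpent-4-enoyl]oxazolidin-2-one
Product: 5 (S)-2-methylpent-4-en-1-ol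
Conditions: LiBH4, H2O (1 equiv), Et2O, 0 °C
Reagents that add atoms: none
Why: Reductive cleavage of the imide by hydride attack at the exocyclic carbonyl should release the primary alcohol without touching the stereocentre and return the oxazolidinone.

**Step 4**
Reactants: 5 (S)-2-methylpent-4-en-1-ol
Product: 6 (S)-2-methylpent-4-enal
Conditions: Dess–Martin periodinane, CH2Cl2, 0 °C to rt; NaHCO3 wash; used at once as a cold solution (volatile)
Reagents that add atoms: none
Why: Dess–Martin oxidation under near-neutral conditions should stop at the aldehyde and is not expected to epimerise the α-stereocentre.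

**Step 5**
Reactants: 2 4-methoxy-3-methylfuran-2(5H)-one; 6 (S)-2-methylpent-4-enal
Product: 7 5-[(2S)-1-hydroxy-2-methylpent-4-en-1-yl]-4-methoxy-3-methylfuran-2(5H)-one (mixture of diastereomers at C5 and the carbinol carbon)
Conditions: LDA, THF, −78 °C; then 6, −78 °C; AcOH quench
Reagents that add atoms: none
Why: Deprotonation at C5 gives the lithium furanolate (a vinylogous ester enolate), whose aldol addition to the aldehyde at −78 °C should outpace enolisation; the two new stereocentres form unselectively but both are erased in step 6.

**Step 6**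
Reactants: 7 5-[(2S)-1-hydroxy-2-methylpent-4-en-1-yl]-4-methoxy-3-methylfuran-2(5H)-one
Product: 9 (5Z)-4-methoxy-3-methyl-5-[(2S)-2-methylpent-4-en-1-ylidene]furan-2(5H)-one, via mesylate 8 (not isolated)
Conditions: MsCl, Et3N, CH2Cl2, 0 °C; then DBU, 0 °C to rt
Reagents that add atoms: none
Why: Mesylation followed by base-induced E1cB elimination through the C5 furanolate is stereoconvergent, since all diastereomers of 8 should collapse to the (Z)-ylidene in which the alkyl group lies syn to the ring oxygen and avoids allylic strain with the C4 methoxy group, while the adjacent (S) centre is not involved.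

**Step 7**
Reactants: 10 furan-3-carbaldehyde; 11 3-(bromomethyl)furan
Product: 15 5-(furan-3-ylmethyl)furan-3-carbaldehyde, via lithium morpholinoalkoxide 12 (not isolated), via C5-lithiated alkoxide 13 (not isolated), via C5-alkylated alkoxide 14 (not isolated)
Conditions: morpholine, n-BuLi, THF, −78 °C; 10; s-BuLi, −78 °C; 11, −78 °C to rt; H2O
Reagents that add atoms: none
Why: In the α-amino alkoxide 12 the bulky substituent shields C2 and C4, so s-BuLi should metalate the remaining α-position C5 (lithiation of an aldehyde protected in situ as its α-amino alkoxide), and SN2 alkylation of 13 by the reactive furylmethyl bromide followed by hydrolytic collapse of 14 should give the 2,4-disubstituted furan.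

**Step 8**
Reactants: 15 5-(furan-3-ylmethyl)furan-3-carbaldehyde
Product: 16 (E)-3-[5-(furan-3-ylmethyl)furan-3-yl]prop-2-enal
Conditions: Ph3P=CHCHO (1.2 equiv), toluene, 80 °C
Reagents that add atoms: (triphenylphosphoranylidene)acetaldehyde, O=CC=P(c1ccccc1)(c1ccccc1)c1ccccc1
Why: Wittig olefination with the stabilised formylmethylene ylide should give the (E)-enal, and the geometry is immaterial because the alkene is reduced in step 9.

**Step 9**
Reactants: 16 (E)-3-[5-(furan-3-ylmethyl)furan-3-yl]prop-2-enal
Product: 17 3-[5-(furan-3-ylmethyl)furan-3-yl]propanal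
Conditions: Hantzsch ester (1.1 equiv), dibenzylammonium trifluoroacetate (10 mol%), THF, rt
Reagents that add atoms: none
Why: Iminium activation of the enal by the secondary ammonium salt and hydride transfer from the Hantzsch ester (organocatalytic conjugate transfer hydrogenation) should reduce only the conjugated C=C bond and leave the aldehyde and both furans intact.

**Step 10**
Reactants: 17 3-[5-(furan-3-ylmethyl)furan-3-yl]propanal
Product: 18 2-(furan-3-ylmethyl)-4-[(3Z)-4-iodopent-3-en-1-yl]furan
Conditions: EtPPh3I, n-BuLi, THF, rt; I2, −78 °C; NaHMDS, −78 to −20 °C; then 17, −78 °C to rt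
Reagents that add atoms: ethyltriphenylphosphonium iodide, CC[P+](c1ccccc1)(c1ccccc1)c1ccccc1.[I-]; iodine, II
Why: Stork–Zhao-type Wittig olefination with the non-stabilised α-iodo ylide is kinetically cis-selective through an early oxaphosphetane transition state and should place iodine cis to the chain, giving the (Z)-2-iodoalkene.

**Step 11**
Reactants: 9 (5Z)-4-methoxy-3-methyl-5-[(2S)-2-methylpent-4-en-1-ylidene]furan-2(5H)-one; 18 2-(furan-3-ylmethyl)-4-[(3Z)-4-iodopent-3-en-1-yl]furan
Product: 20 (5Z)-5-[(2S,6Z)-9-[5-(furan-3-ylmethyl)furan-3-yl]-2,6-dimethylnon-6-en-1-ylidene]-4-methoxy-3-methylfuran-2(5H)-one, via B-alkyl-9-BBN borane 19 (not isolated)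
Conditions: 9-BBN dimer, THF, 0 °C to rt; then 18, [1,1'-bis(diphenylphosphino)ferrocene]palladium dichloride Pd(dppf)Cl2 (10 mol%), AsPh3, aq K3PO4, DMF, rt
Reagents that add atoms: none
Why: Anti-Markovnikov hydroboration with 9-BBN turns the terminal vinyl group of 9 into the primary alkylborane 19, whose hydroxyborate transmetalates to the alkenylpalladium iodide formed by oxidative addition of zerovalent palladium into the C–I bond of 18, and reductive elimination then forms the C(sp3)–C(sp2) bond. The closest known reaction type is the B-alkyl Suzuki–Miyaura coupling of alkyl-9-BBN reagents with (Z)-2-iodo-2-alkenes, an established way to build methyl-bearing (Z)-trisubstituted alkenes in polyketide synthesis. No ring is closed and no stereocentre is created: oxidative addition and reductive elimination both proceed with retention, so the (Z) geometry of 18 should pass unchanged into 20, and the (S) centre set in step 2, three carbons from boron, is not touched. The step needs chemoselective hydroboration, which the bulk of 9-BBN secures by reacting only with the monosubstituted alkene and not with the trisubstituted, conjugated exocyclic alkene or the lactone carbonyl. It also needs coupling to outrun β-hydride elimination, which the wide bite angle of dppf together with AsPh3 favours, and phosphate in place of hydroxide or carbonate is chosen to spare the enol lactone.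

**Step 12**
Reactants: 20 (5Z)-5-[(2S,6Z)-9-[5-(furan-3-ylmethyl)furan-3-yl]-2,6-dimethylnon-6-en-1-ylidene]-4-methoxy-3-methylfuran-2(5H)-one
Product: 21 (5Z)-5-[(2S,6Z)-9-[5-(furan-3-ylmethyl)furan-3-yl]-2,6-dimethylnon-6-en-1-ylidene]-4-hydroxy-3-methylfuran-2(5H)-one (target)
Conditions: NaSEt, DMF, rt; then 1 M HCl, 0 °C
Reagents that add atoms: none
Why: SN2 O-demethylation of the vinylogous methyl ester by the soft thiolate, with the tetronate anion as leaving group, should free the tetronic acid without touching the alkenes, the furans or the stereocentre.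

**Compound list**
1 | 3-methyltetronic acid (4-hydroxy-3-methylfuran-2(5H)-one) | CC1=C(O)COC1=O | starting material
2 | 4-methoxy-3-methylfuran-2(5H)-one | COC1=C(C)C(=O)OC1 | intermediate
3 | (R)-4-benzyl-3-propionyloxazolidin-2-one | CCC(=O)N1[C@H](Cc2ccccc2)COC1=O | starting material
4 | (R)-4-benzyl-3-[(S)-2-methylpent-4-enoyl]oxazolidin-2-one | C=CC[C@H](C)C(=O)N1[C@H](Cc2ccccc2)COC1=O | intermediate
5 | (S)-2-methylpent-4-en-1-ol | C=CC[C@H](C)CO | intermediate
6 | (S)-2-methylpent-4-enal | C=CC[C@H](C)C=O | intermediate
7 | 5-[(2S)-1-hydroxy-2-methylpent-4-en-1-yl]-4-methoxy-3-methylfuran-2(5H)-one (diastereomer mixture at C5 and the carbinol carbon) | C=CC[C@H](C)C(O)C1OC(=O)C(C)=C1OC | intermediate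
8 | methanesulfonate of 7 (not isolated) | C=CC[C@H](C)C(OS(C)(=O)=O)C1OC(=O)C(C)=C1OC | intermediate
9 | (5Z)-4-methoxy-3-methyl-5-[(2S)-2-methylpent-4-en-1-ylidene]furan-2(5H)-one | CC1=C(OC)/C(=C/[C@@H](C)CC=C)OC1=O | intermediate
10 | furan-3-carbaldehyde | O=Cc1ccoc1 | starting material
11 | 3-(bromomethyl)furan | BrCc1ccoc1 | starting material
12 | lithium (furan-3-yl)(morpholin-4-yl)methanolate (not isolated) | [Li]OC(N1CCOCC1)c1ccoc1 | intermediate
13 | lithium (5-lithiofuran-3-yl)(morpholin-4-yl)methanolate (not isolated) | [Li]OC(N1CCOCC1)c1coc([Li])c1 | intermediate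
14 | lithium [5-(furan-3-ylmethyl)furan-3-yl](morpholin-4-yl)methanolate (not isolated) | [Li]OC(N1CCOCC1)c1coc(Cc2ccoc2)c1 | intermediate
15 | 5-(furan-3-ylmethyl)furan-3-carbaldehyde | O=Cc1coc(Cc2ccoc2)c1 | intermediate
16 | (E)-3-[5-(furan-3-ylmethyl)furan-3-yl]prop-2-enal | O=C/C=C/c1coc(Cc2ccoc2)c1 | intermediate
17 | 3-[5-(furan-3-ylmethyl)furan-3-yl]propanal | O=CCCc1coc(Cc2ccoc2)c1 | intermediate
18 | 2-(furan-3-ylmethyl)-4-[(3Z)-4-iodopent-3-en-1-yl]furan | I/C(C)=C\CCc1coc(Cc2ccoc2)c1 | intermediate
19 | (5Z)-5-[(2S)-5-(9-borabicyclo[3.3.1]nonan-9-yl)-2-methylpentylidene]-4-methoxy-3-methylfuran-2(5H)-one (not isolated) | CC1=C(OC)/C(=C/[C@@H](C)CCCB2C3CCCC2CCC3)OC1=O | intermediate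
20 | (5Z)-5-[(2S,6Z)-9-[5-(furan-3-ylmethyl)furan-3-yl]-2,6-dimethylnon-6-en-1-ylidene]-4-methoxy-3-methylfuran-2(5H)-one | CC1=C(OC)/C(=C/[C@@H](C)CCC/C(C)=C\CCc2coc(Cc3ccoc3)c2)OC1=O | intermediate
21 | (5Z)-5-[(2S,6Z)-9-[5-(furan-3-ylmethyl)furan-3-yl]-2,6-dimethylnon-6-en-1-ylidene]-4-hydroxy-3-methylfuran-2(5H)-one | CC1=C(O)/C(=C/[C@@H](C)CCC/C(C)=C\CCc2coc(Cc3ccoc3)c2)OC1=O | target

**Step count.** Total: 12 steps. Longest linear sequence: 7 steps (steps 2, 3, 4, 5, 6, 11, 12).

**Steps most likely to fail**

Step 11. The aqueous base may open the enol lactone, and transmetalation at the α-methyl-substituted alkenylpalladium may be slow enough for protodeboronation and β-hydride elimination to compete. The fallback sets out from 9 and comes back at 20 through a base-free Negishi coupling. Hydroboration of 9 with 9-BBN (through 19) followed by oxidation with NaBO3·4H2O would give (5Z)-5-[(2S)-5-hydroxy-2-methylpentylidene]-4-methoxy-3-methylfuran-2(5H)-one F6. Treatment with I2, PPh3 and imidazole would give (5Z)-5-[(2S)-5-iodo-2-methylpentylidene]-4-methoxy-3-methylfuran-2(5H)-one F7. Insertion of zinc dust in the presence of LiCl in THF would give the corresponding alkylzinc iodide F8. Coupling of F8 with 18 under Pd(dppf)Cl2 in THF/DMA at rt would form the same bond with retention of the alkene geometry and deliver 20.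

Step 10. The α-iodo ylide may decompose or lose iodine before olefination, and the cis selectivity of the olefination may erode. The fallback sets out from 17 and comes back at 20. Corey–Fuchs dibromo-olefination of 17 (CBr4, PPh3, CH2Cl2, 0 °C) would give 4-(4,4-dibromobut-3-en-1-yl)-2-(furan-3-ylmethyl)furan F4. A trans-selective Negishi monomethylation (MeZnCl, Pd(PPh3)4, THF, 0 °C to rt), in which oxidative addition occurs at the less hindered C–Br bond trans to the chain, would give 4-[(3Z)-4-bromopent-3-en-1-yl]-2-(furan-3-ylmethyl)furan F5. F5 would then take the place of 18 in step 11 (same borane 19, Pd(OAc)2 with SPhos, 50 °C), so the alkene geometry would be set by site-selective coupling and not by a kinetic olefination.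

Step 7. Halogen–lithium exchange between the aryllithium and the furylmethyl bromide may lead to homocoupling, and the aggregated dianion may alkylate incompletely. The fallback sets out from 10 and 11 and comes back at 15 with the polarity of the union reversed. Compound 13, generated from 10 as in step 7, would be quenched with I2 to give lithium (5-iodofuran-3-yl)(morpholin-4-yl)methanolate F1, which is hydrolysed on work-up to 5-iodofuran-3-carbaldehyde F2. Compound 11 would be converted by zinc dust and LiCl in THF into (furan-3-ylmethyl)zinc bromide F3. A Negishi coupling of F2 with F3 (Pd(PPh3)4, THF, rt) would give 15.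

**Further compounds**
F1 | step 7 | lithium (5-iodofuran-3-yl)(morpholin-4-yl)methanolate (not isolated) | [Li]OC(N1CCOCC1)c1coc(I)c1
F2 | step 7 | 5-iodofuran-3-carbaldehyde | O=Cc1coc(I)c1
F3 | step 7 | (furan-3-ylmethyl)zinc bromide | Br[Zn]Cc1ccoc1
F4 | step 10 | 4-(4,4-dibromobut-3-en-1-yl)-2-(furan-3-ylmethyl)furan | BrC(Br)=CCCc1coc(Cc2ccoc2)c1
F5 | step 10 | 4-[(3Z)-4-bromopent-3-en-1-yl]-2-(furan-3-ylmethyl)furan | Br/C(C)=C\CCc1coc(Cc2ccoc2)c1
F6 | step 11 | (5Z)-5-[(2S)-5-hydroxy-2-methylpentylidene]-4-methoxy-3-methylfuran-2(5H)-one | CC1=C(OC)/C(=C/[C@@H](C)CCCO)OC1=O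
F7 | step 11 | (5Z)-5-[(2S)-5-iodo-2-methylpentylidene]-4-methoxy-3-methylfuran-2(5H)-one | CC1=C(OC)/C(=C/[C@@H](C)CCCI)OC1=O
F8 | step 11 | [(4S,5Z)-5-(3-methoxy-4-methyl-5-oxofuran-2(5H)-ylidene)-4-methylpentyl]zinc iodide | CC1=C(OC)/C(=C/[C@@H](C)CCC[Zn]I)OC1=O
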